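## Structural features

The target is a spiro[5.5]undecane of the chamigrane type, numbered here with C6 as the spiro carbon, C1–C5 in ring B and C7–C11 in ring A. Ring B carries an exocyclic methylene on C1 (C15), a doubly allylic secondary carbinol at C2, a bromoalkene C3=C4 and a gem-dimethyl carbon C5, so C6 sits between an sp2 carbon and a fully substituted sp3 carbon. Ring A is saturated and carries on adjacent carbons a tertiary chloride with a methyl group (C9) and a secondary bromide (C10); the halogens are trans, both equatorial in the chair that keeps C5 equatorial, and bromine is cis to C5. The stereocentres are C2 (R), isolated in ring B, the spiro centre C6 (S), and the contiguous pair C9 (S) and C10 (S); C6 and C10 stand 1,3 through C11. Fragile groups are the C2–O bond (ionisation, allylic transposition), the tertiary chloride β to bromine (elimination, halonium shifts), the exocyclic alkene (epoxidation, and a Michael acceptor whenever C2 is a ketone) and the alkenyl bromide (metal exchange). The real difficulty is the quaternary spiro centre next to the gem-dimethyl carbon, its configuration relative to the remote C9/C10 pair, and the placing of two equatorial halogens on a ring whose C10 is screened by the axial C9 methyl on one face and by C1/C15 on the other. The key step exploits the fact that C9, a fully substituted carbon with methyl and a heteroatom next to the heteroatom-bearing C10, is the retron of a ketol between two identical 3-oxobutyl arms on C6; choosing which arm acts as enamine donor closes ring A and fixes C6, C9 and C10 together.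

## Logic of the disconnections

24 is cut at the O–Si bond of C2 to give 23. The doubly allylic C2–O bond must stay masked while ring A is handled with electrophiles. The demand is a buffered fluoride cleavage that eliminates neither halide.

23 is cut at C9–Cl and C10–Br, with bromine put back on C9 and oxygen on C10, to give 20 (through 21 and 22). An external nucleophile cannot reach C10, so bromine is brought there from the neighbouring carbon through a bromonium ion and chloride then enters at the tertiary carbon. Both carbon–halogen bonds and their trans relation then come from one trans-diaxial precursor. The demand is a leaving group on C10 antiperiplanar to C9–Br, chloride attack at C9 and not C10, and no proton loss.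

20 is cut at C9–Br with closure of a C9–O bond to give 19. Opening of an epoxide at its tertiary carbon anti to oxygen is favoured both electronically and conformationally. This turns halogen stereochemistry into oxygen stereochemistry; the demand is a bromide source mild enough for the silyl ether.

19 is cut at the epoxide C10–O bond to give 17 (through 18). Intramolecular closure inverts C10 without external attack, and a trans diol is what oxidative cleavage of a ketol delivers. The demand is selective activation of the secondary hydroxyl and closure faster than ring contraction.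

17 is cut at C10–O with restoration of the C10–acetyl bond to give 15 (through 16). An oxygen insertion with retention lets the aldol stereochemistry be used, and the C9/C10 pattern becomes a β-hydroxy ketone. The demand is an oxidant that attacks the ketone and none of the three alkenes, with the secondary carbon migrating.

15 is cut at C9–C10 to give 12 (through 13 and 14). This removes ring A and three stereocentres at once; 12 has two identical arms and only C2 as a stereocentre. The demand is a catalyst that chooses the arm and the face, and a precursor that has no other enolisable or electrophilic site and is made without base.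

12 is cut at both CH3–C(=O) bonds to give 10 (through 11). Free methyl ketones would cyclise or be reduced in the earlier steps, so the arms are carried as esters. The demand is single addition of a methyl nucleophile to each arm and a neutral unveiling.

10 is cut at O–Si and at the C2–H bond to give 8 (through 9). A reagent-controlled reduction sets C2, and everything before it is achiral. The demand is discrimination between two alkenyl arms and 1,2-reduction.

8 is cut at C4–Br, with the oxygen moved from C2 back to C4 as a vinylogous ester, to give 7. The bromoenone is the halide form of a 1,3-dicarbonyl, which traces ring B to a dione enol ether. The demand is a regiospecific transposition.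

7 is cut at C1=C15 to give 6. The C1 carbonyl is what makes C6 nucleophilic, so the olefination must follow the installation of the arms. The demand is methylenation of a hindered ketone beside two esters and a vinylogous ester.

6 is cut at both C6–CH2 bonds to give 3 and two molecules of 4 (through 5, which holds the first arm). Each arm is a conjugate adduct and C6 is the only enolisable carbon of 3, so both arms and the vicinal quaternary pair arise in one operation without a stereocentre in the product. The demand is a second addition next to the gem-dimethyl carbon without self-condensation.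

3 is cut at the C1 carbonyl oxygen and at O–CH3 to give 1 (through 2). 1 already holds the gem-dimethyl carbon and the oxygens of C2 and C4. The demand is regioselective enol ether formation and oxidation at the single allylic methylene.

## Other disconnections considered

Alternative 1: The cut is the C6–C11 bond, with a C9=C10 alkene in place of the ring A heteroatoms. In the forward step EtAlCl2 activates a cross-conjugated ring B bromodienone whose C6 side chain ends in a tertiary allylsilane; the terminal alkene carbon adds to C6 anti to silicon and gives (6S)-4-bromo-5,5,9-trimethylspiro[5.5]undeca-3,9-dien-2-one (A1).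
- In its favour: the quaternary centre next to the gem-dimethyl carbon comes from an intramolecular conjugate addition, which is more dependable at so congested a carbon than the double Michael addition of the chosen plan. On this point the alternative is the better one. The ring B ketone and bromoalkene are also already in place.
- Against it here: the chirality must first be built stoichiometrically into the silane stereocentre, and a gem-dimethyl dienone under a strong Lewis acid can rearrange. A1 lacks C15, and both halogens must then be added to the ring A alkene; trans-diaxial opening of a bromonium ion on the preformed spirocycle should favour bromine trans to C5, the opposite of the target.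
- Comparison: it sets one stereocentre where the chosen step sets three, uses substrate control where the chosen step uses catalysis, and is no shorter once the silane synthesis is counted. The late halogenation problem is equal in both plans.

Alternative 2: The cuts are C6–C7 and C10–C11. In the forward step a C6-formyl derivative of the ring B methoxy ene-dione adds in conjugate fashion to a simple four-carbon methyl enone under a chiral amine–thiourea, and aldol condensation of the new methyl ketone onto the formyl carbon gives (6R)-2-methoxy-5,5-dimethylspiro[5.5]undeca-2,10-diene-1,4,9-trione (A2; same spatial arrangement at C6 as the target).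
- In its favour: the nucleophile is a 1,3-dicarbonyl, so the bond to C6 forms under mild catalysis and only one chain has to be attached at the congested carbon. This is better than the chosen plan at that bond. The early ring B chemistry is the same in both plans, which is an equal point.
- Against it here: the catalyst must tell apart the two faces of a planar, hindered enol whose ring neighbours differ little. A2 still needs the C9 methyl (a 1,2-addition with facial control), saturation of the enone and both halogens, with the same diequatorial problem.
- Comparison: one stereocentre is set against three, face selection replaces arm selection, and more ring A steps follow the key step.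

Alternative 3: The cut is C4–C5 in ring B. In the forward step Fe(acac)3/PhSiH3 transfers a hydrogen atom to an isopropenyl group on C6, the tertiary radical adds 6-endo to a dibromovinyl ketone and loss of a bromine atom gives 4-bromo-5,5-dimethylspiro[5.5]undec-3-ene-2,9-dione 9-ethylene ketal (A3).
- In its favour: the vicinal quaternary pair and the bromoalkene arise in one radical step that is indifferent to congestion, which is better than the chosen plan for that bond. A3 is achiral, so nothing can be lost at that stage, an equal point.
- Against it here: C6 becomes a stereocentre only when ring A is later desymmetrised, so all four stereocentres are postponed. The 6-endo versus 5-exo choice and reduction of C–Br by the hydride source are open, and C15 and the C2 carbinol remain to be added.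
- Comparison: the chosen plan fixes C6 in the ring-forming step under catalyst control; the radical plan is mechanistically more robust at the quaternary carbon but comparable or longer in step count.

Key step: step 10

Remark: descriptors use the numbering C6 (spiro), C1–C5 (ring B, C15 on C1) and C7–C11 (ring A); ring A is assumed to prefer the chair with C5 equatorial and C1 axial, and all stereochemical arguments in ring A use this chair.

## Route

Step 1
Reactants: 1 4,4-dimethylcyclohexane-1,3-dione
Product: 2 3-methoxy-6,6-dimethylcyclohex-2-en-1-one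
Conditions: MeOH, TsOH (cat.), 3 Å MS, reflux
Reagents that add atoms: methanol, CO
Why: Acid-catalysed enol etherification of a cyclic 1,3-dione; methanol should add to the carbonyl remote from the gem-dimethyl carbon, so the vinylogous ester keeps its carbonyl next to C5, and the minor regioisomer is removed by chromatography.

Step 2
Reactants: 2 3-methoxy-6,6-dimethylcyclohex-2-en-1-one
Product: 3 2-methoxy-5,5-dimethylcyclohex-2-ene-1,4-dione
Conditions: Rh2(cap)4 (1 mol %; cap = caprolactamate), tBuOOH, K2CO3, CH2Cl2, rt
Reagents that add atoms: tert-butyl hydroperoxide, CC(C)(C)OO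
Why: Allylic C–H oxidation of the γ-methylene of an enone to the ene-1,4-dione; the only allylic methylene is C1, because the carbon on the other side of the carbonyl is quaternary, and the new ketone is the one that will acidify C6.

Step 3
Reactants: 3 2-methoxy-5,5-dimethylcyclohex-2-ene-1,4-dione, 4 methyl acrylate (2.5 equiv; two molecules are taken up)
Product: 6 dimethyl 3,3'-(3-methoxy-6,6-dimethyl-2,5-dioxocyclohex-3-ene-1,1-diyl)dipropanoate, via mono-adduct 5 (not isolated)
Conditions: methyl acrylate (2.5 equiv), KOtBu (0.2 equiv), THF/tBuOH, 0 °C → rt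
Reagents that add atoms: methyl acrylate (the second molecule of 4), C=CC(=O)OC
Why: Base-catalysed double Michael addition: C6 is the only enolisable carbon, its enolate adds to the unsubstituted terminus of 4 to give mono-adduct 5, and the remaining C6–H of 5 is removed again and adds to a second molecule of 4. Conjugate addition tolerates the neighbouring gem-dimethyl carbon far better than SN2 alkylation would, and the quaternary carbon of 6 is not a stereocentre.

Step 4
Reactants: 6 dimethyl 3,3'-(3-methoxy-6,6-dimethyl-2,5-dioxocyclohex-3-ene-1,1-diyl)dipropanoate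
Product: 7 dimethyl 3,3'-(3-methoxy-6,6-dimethyl-2-methylidene-5-oxocyclohex-3-ene-1,1-diyl)dipropanoate
Conditions: Zn, CH2Br2, TiCl4, THF/CH2Cl2, 0 °C → rt
Reagents that add atoms: dibromomethane, BrCBr
Why: Takai–Lombardo methylenation; the non-basic zinc/titanium reagent accepts hindered conjugated ketones and should leave the esters and the deactivated vinylogous ester carbonyl (C4) alone.

Step 5
Reactants: 7 dimethyl 3,3'-(3-methoxy-6,6-dimethyl-2-methylidene-5-oxocyclohex-3-ene-1,1-diyl)dipropanoate
Product: 8 dimethyl 3,3'-(5-bromo-6,6-dimethyl-2-methylidene-3-oxocyclohex-4-ene-1,1-diyl)dipropanoate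
Conditions: (COBr)2, DMF (cat.), CH2Cl2, 0 °C → rt
Reagents that add atoms: oxalyl bromide, O=C(Br)C(=O)Br
Why: Vilsmeier-type conversion of a vinylogous ester into the transposed β-bromo enone (O-acylation of the C4 carbonyl, addition–elimination of bromide at C4, demethylation of the C2 oxocarbenium by bromide); the mechanism fixes bromine on C4 and the ketone on C2.

Step 6
Reactants: 8 dimethyl 3,3'-(5-bromo-6,6-dimethyl-2-methylidene-3-oxocyclohex-4-ene-1,1-diyl)dipropanoate
Product: 9 dimethyl 3,3'-[(3R)-5-bromo-3-hydroxy-6,6-dimethyl-2-methylidenecyclohex-4-ene-1,1-diyl]dipropanoate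
Conditions: (S)-2-methyl-CBS-oxazaborolidine (20 mol %), catecholborane, toluene, −78 °C
Reagents that add atoms: none
Why: Corey–Bakshi–Shibata reduction; the α-branched C1 alkenyl arm next to quaternary C6 should act as the large group and the unbranched C3 arm as the small one, so the S catalyst should give the R carbinol, and catecholborane at low temperature favours 1,2- over 1,4-reduction.

Step 7
Reactants: 9 dimethyl 3,3'-[(3R)-5-bromo-3-hydroxy-6,6-dimethyl-2-methylidenecyclohex-4-ene-1,1-diyl]dipropanoate
Product: 10 dimethyl 3,3'-[(3R)-5-bromo-3-{[tert-butyl(dimethyl)silyl]oxy}-6,6-dimethyl-2-methylidenecyclohex-4-ene-1,1-diyl]dipropanoate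
Conditions: TBSOTf, 2,6-lutidine, CH2Cl2, −78 → 0 °C
Reagents that add atoms: tert-butyldimethylsilyl triflate, CC(C)(C)[Si](C)(C)OS(=O)(=O)C(F)(F)F
Why: Silylation of a hindered secondary allylic alcohol with a silyl triflate; the ether keeps ring B free of any Michael acceptor and shields the doubly allylic C–O bond.

Step 8
Reactants: 10 dimethyl 3,3'-[(3R)-5-bromo-3-{[tert-butyl(dimethyl)silyl]oxy}-6,6-dimethyl-2-methylidenecyclohex-4-ene-1,1-diyl]dipropanoate
Product: 11 3,3'-[(3R)-5-bromo-3-{[tert-butyl(dimethyl)silyl]oxy}-6,6-dimethyl-2-methylidenecyclohex-4-ene-1,1-diyl]bis(N-methoxy-N-methylpropanamide)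
Conditions: MeNHOMe·HCl (4 equiv), iPrMgCl (8 equiv), THF, −20 °C
Reagents that add atoms: N,O-dimethylhydroxylamine hydrochloride, CNOC.Cl
Why: Aminolysis of both methyl esters by the magnesium amide to give Weinreb amides; the temperature is too low for Dieckmann closure of the two arms or for bromine–magnesium exchange at the alkenyl bromide.

Step 9
Reactants: 11 3,3'-[(3R)-5-bromo-3-{[tert-butyl(dimethyl)silyl]oxy}-6,6-dimethyl-2-methylidenecyclohex-4-ene-1,1-diyl]bis(N-methoxy-N-methylpropanamide)
Product: 12 4,4'-[(3R)-5-bromo-3-{[tert-butyl(dimethyl)silyl]oxy}-6,6-dimethyl-2-methylidenecyclohex-4-ene-1,1-diyl]di(butan-2-one)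
Conditions: MeMgBr (3 equiv), THF, 0 °C; cold aq. NH4Cl
Reagents that add atoms: methylmagnesium bromide, C[Mg]Br
Why: Weinreb ketone synthesis on both arms; the chelated adducts prevent over-addition and keep both ketones masked until a cold, weakly acidic quench, so no base-mediated aldol closure can precede the catalytic step.

Step 10
Reactants: 12 4,4'-[(3R)-5-bromo-3-{[tert-butyl(dimethyl)silyl]oxy}-6,6-dimethyl-2-methylidenecyclohex-4-ene-1,1-diyl]di(butan-2-one)
Product: 15 1-[(2R,6S,9S,10S)-4-bromo-2-{[tert-butyl(dimethyl)silyl]oxy}-9-hydroxy-5,5,9-trimethyl-1-methylidenespiro[5.5]undec-3-en-10-yl]ethan-1-one, via proline enamine 13 (not isolated), via ketol iminium 14 (not isolated)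
Conditions: (S)-proline (30 mol %), DMSO, rt
Reagents that add atoms: none
Why: (S)-Proline condenses reversibly with either ketone; the methyl-side enamines could only close an eight-membered ring, so the reaction should funnel through the E enamine 13 at C10, whose α-carbon adds to the C9 carbonyl of the other arm, and hydrolysis of iminium 14 releases 15 and the catalyst. The closest known reaction type is the proline-catalysed 6-enolexo aldol cyclisation of 1,7-dicarbonyl compounds through a hydrogen-bonded chair. Ring A closes in the 6-(enolexo)-exo-trig mode. C10 is set by the catalyst, whose carboxylic acid brings the acceptor to one enamine face; for (S)-proline this is expected to be the face that gives 10S, by analogy with its anti aldols of cyclic ketones. C9 is set by the hydrogen bond from the carboxylic acid to the acceptor oxygen, which holds that oxygen equatorial and trans to the acyl group and leaves the methyl axial, giving 9S. C6 is set by the choice of donor arm: in the chair the bulky C5 is equatorial and C1 axial, so the equatorial acyl group ends cis to C5 (6S). The step needs selection between two diastereotopic arms and anti addition; ring B helps by having no enolisable hydrogen and no Michael acceptor, and the fixed 2R centre makes any mis-selected isomer a separable diastereomer.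

Step 11
Reactants: 15 1-[(2R,6S,9S,10S)-4-bromo-2-{[tert-butyl(dimethyl)silyl]oxy}-9-hydroxy-5,5,9-trimethyl-1-methylidenespiro[5.5]undec-3-en-10-yl]ethan-1-one
Product: 16 (2R,6S,9S,10S)-4-bromo-2-{[tert-butyl(dimethyl)silyl]oxy}-9-hydroxy-5,5,9-trimethyl-1-methylidenespiro[5.5]undec-3-en-10-yl acetate
Conditions: Me3SiOOSiMe3, SnCl4 (10 mol %), trans-cyclohexane-1,2-diamine (10 mol %), 4 Å MS, CH2Cl2, 0 °C → rt
Reagents that add atoms: bis(trimethylsilyl) peroxide, C[Si](C)(C)OO[Si](C)(C)C
Why: Baeyer–Villiger oxidation with a silyl peroxide under Lewis acid catalysis, a combination that oxidises ketones without epoxidising alkenes; the secondary C10 migrates in preference to methyl with retention, so the new C10–O bond keeps the equatorial orientation.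

Step 12
Reactants: 16 (2R,6S,9S,10S)-4-bromo-2-{[tert-butyl(dimethyl)silyl]oxy}-9-hydroxy-5,5,9-trimethyl-1-methylidenespiro[5.5]undec-3-en-10-yl acetate
Product: 17 (2R,6S,9S,10S)-4-bromo-2-{[tert-butyl(dimethyl)silyl]oxy}-5,5,9-trimethyl-1-methylidenespiro[5.5]undec-3-ene-9,10-diol
Conditions: K2CO3, MeOH, 0 °C → rt
Reagents that add atoms: none
Why: Base-catalysed transesterification of the acetate with methanol; no stereocentre is touched.

Step 13
Reactants: 17 (2R,6S,9S,10S)-4-bromo-2-{[tert-butyl(dimethyl)silyl]oxy}-5,5,9-trimethyl-1-methylidenespiro[5.5]undec-3-ene-9,10-diol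
Product: 19 tert-butyl{[(2R,6S,9S,10R)-4-bromo-9,10-epoxy-5,5,9-trimethyl-1-methylidenespiro[5.5]undec-3-en-2-yl]oxy}dimethylsilane, via mesylate 18 (not isolated)
Conditions: MsCl, Et3N, CH2Cl2, 0 °C; then KOtBu, THF, 0 °C → rt
Reagents that add atoms: none
Why: Selective mesylation of the secondary hydroxyl followed by intramolecular Williamson closure by the tertiary alkoxide; the displacement inverts C10 and keeps C9, placing the epoxide oxygen on the ring A face anti to C5 without any external nucleophile having to approach the screened C10.

Step 14
Reactants: 19 tert-butyl{[(2R,6S,9S,10R)-4-bromo-9,10-epoxy-5,5,9-trimethyl-1-methylidenespiro[5.5]undec-3-en-2-yl]oxy}dimethylsilane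
Product: 20 (2R,6S,9R,10R)-4,9-dibromo-2-{[tert-butyl(dimethyl)silyl]oxy}-5,5,9-trimethyl-1-methylidenespiro[5.5]undec-3-en-10-ol
Conditions: MgBr2·OEt2, Et2O/toluene, −20 → 0 °C; aq. NH4Cl
Reagents that add atoms: magnesium bromide, Br[Mg]Br
Why: Lewis-acid-assisted opening of the epoxide by bromide; attack at tertiary C9 anti to oxygen is both the Markovnikov and the trans-diaxial (Fürst–Plattner) mode, giving axial bromine on C9 (cis to C5) and axial hydroxyl on C10 with inversion at C9.

Step 15
Reactants: 20 (2R,6S,9R,10R)-4,9-dibromo-2-{[tert-butyl(dimethyl)silyl]oxy}-5,5,9-trimethyl-1-methylidenespiro[5.5]undec-3-en-10-ol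
Product: 23 tert-butyl{[(2R,6S,9S,10S)-4,10-dibromo-9-chloro-5,5,9-trimethyl-1-methylidenespiro[5.5]undec-3-en-2-yl]oxy}dimethylsilane, via triflate 21 (not isolated), via bromonium triflate 22 (not isolated)
Conditions: Tf2O, 2,6-di-tert-butyl-4-methylpyridine, CH2Cl2, −78 °C; then Bu4NCl, −78 → 0 °C
Reagents that add atoms: tetrabutylammonium chloride, CCCC[N+](CCCC)(CCCC)CCCC.[Cl-]
Why: Substitution with neighbouring bromine participation and 1,2-bromine shift: the axial triflate leaves with assistance from the antiperiplanar C9–Br, and chloride should open bromonium ion 22 at its tertiary, more cationic carbon C9 anti to bromine, so bromine arrives on C10 and chlorine on C9 with inversion at both centres (9S, 10S); return of chloride to C10 is hindered by the axial C1.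

Step 16
Reactants: 23 tert-butyl{[(2R,6S,9S,10S)-4,10-dibromo-9-chloro-5,5,9-trimethyl-1-methylidenespiro[5.5]undec-3-en-2-yl]oxy}dimethylsilane
Product: 24 (2R,6S,9S,10S)-4,10-dibromo-9-chloro-5,5,9-trimethyl-1-methylidenespiro[5.5]undec-3-en-2-ol
Conditions: Bu4NF, AcOH, THF, 0 °C
Reagents that add atoms: none
Why: Fluoride cleavage of the silyl ether buffered with acetic acid; the equatorial C–Br and C–Cl bonds have no antiperiplanar hydrogen in the preferred chair, so E2 elimination should not compete.

## Compound list

1 | 4,4-dimethylcyclohexane-1,3-dione | O=C1CC(=O)C(C)(C)CC1 | starting material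
2 | 3-methoxy-6,6-dimethylcyclohex-2-en-1-one | COC1=CC(=O)C(C)(C)CC1 | intermediate
3 | 2-methoxy-5,5-dimethylcyclohex-2-ene-1,4-dione | COC1=CC(=O)C(C)(C)CC1=O | intermediate
4 | methyl acrylate | C=CC(=O)OC | starting material
5 | methyl 3-(3-methoxy-6,6-dimethyl-2,5-dioxocyclohex-3-en-1-yl)propanoate (racemic mono-adduct) | COC(=O)CCC1C(=O)C(OC)=CC(=O)C1(C)C | intermediate
6 | dimethyl 3,3'-(3-methoxy-6,6-dimethyl-2,5-dioxocyclohex-3-ene-1,1-diyl)dipropanoate | COC(=O)CCC1(CCC(=O)OC)C(=O)C(OC)=CC(=O)C1(C)C | intermediate
7 | dimethyl 3,3'-(3-methoxy-6,6-dimethyl-2-methylidene-5-oxocyclohex-3-ene-1,1-diyl)dipropanoate | COC(=O)CCC1(CCC(=O)OC)C(=C)C(OC)=CC(=O)C1(C)C | intermediate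
8 | dimethyl 3,3'-(5-bromo-6,6-dimethyl-2-methylidene-3-oxocyclohex-4-ene-1,1-diyl)dipropanoate | COC(=O)CCC1(CCC(=O)OC)C(=C)C(=O)C=C(Br)C1(C)C | intermediate
9 | dimethyl 3,3'-[(3R)-5-bromo-3-hydroxy-6,6-dimethyl-2-methylidenecyclohex-4-ene-1,1-diyl]dipropanoate | C=C1[C@H](O)C=C(Br)C(C)(C)C1(CCC(=O)OC)CCC(=O)OC | intermediate
10 | dimethyl 3,3'-[(3R)-5-bromo-3-{[tert-butyl(dimethyl)silyl]oxy}-6,6-dimethyl-2-methylidenecyclohex-4-ene-1,1-diyl]dipropanoate | C=C1[C@H](O[Si](C)(C)C(C)(C)C)C=C(Br)C(C)(C)C1(CCC(=O)OC)CCC(=O)OC | intermediate
11 | 3,3'-[(3R)-5-bromo-3-{[tert-butyl(dimethyl)silyl]oxy}-6,6-dimethyl-2-methylidenecyclohex-4-ene-1,1-diyl]bis(N-methoxy-N-methylpropanamide) | C=C1[C@H](O[Si](C)(C)C(C)(C)C)C=C(Br)C(C)(C)C1(CCC(=O)N(C)OC)CCC(=O)N(C)OC | intermediate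
12 | 4,4'-[(3R)-5-bromo-3-{[tert-butyl(dimethyl)silyl]oxy}-6,6-dimethyl-2-methylidenecyclohex-4-ene-1,1-diyl]di(butan-2-one) | C=C1[C@H](O[Si](C)(C)C(C)(C)C)C=C(Br)C(C)(C)C1(CCC(C)=O)CCC(C)=O | intermediate
13 | (2S)-1-{(2E)-4-[(1S,3R)-5-bromo-3-{[tert-butyl(dimethyl)silyl]oxy}-6,6-dimethyl-2-methylidene-1-(3-oxobutyl)cyclohex-4-en-1-yl]but-2-en-2-yl}pyrrolidine-2-carboxylic acid (enamine of the donor arm) | C=C1[C@H](O[Si](C)(C)C(C)(C)C)C=C(Br)C(C)(C)[C@@]1(CCC(C)=O)C/C=C(C)/N2CCC[C@H]2C(=O)O | intermediate
14 | (2S)-1-{1-[(2R,6S,9S,10R)-4-bromo-2-{[tert-butyl(dimethyl)silyl]oxy}-9-hydroxy-5,5,9-trimethyl-1-methylidenespiro[5.5]undec-3-en-10-yl]ethylidene}pyrrolidin-1-ium-2-carboxylate (same spatial arrangement at C10 as 15) | C=C1[C@H](O[Si](C)(C)C(C)(C)C)C=C(Br)C(C)(C)[C@]12CC[C@](C)(O)[C@@H](C(C)=[N+]3CCC[C@H]3C([O-])=O)C2 | intermediate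
15 | 1-[(2R,6S,9S,10S)-4-bromo-2-{[tert-butyl(dimethyl)silyl]oxy}-9-hydroxy-5,5,9-trimethyl-1-methylidenespiro[5.5]undec-3-en-10-yl]ethan-1-one (acetyl cis to C5, hydroxyl trans to acetyl) | C=C1[C@H](O[Si](C)(C)C(C)(C)C)C=C(Br)C(C)(C)[C@]12CC[C@](C)(O)[C@@H](C(C)=O)C2 | intermediate
16 | (2R,6S,9S,10S)-4-bromo-2-{[tert-butyl(dimethyl)silyl]oxy}-9-hydroxy-5,5,9-trimethyl-1-methylidenespiro[5.5]undec-3-en-10-yl acetate | C=C1[C@H](O[Si](C)(C)C(C)(C)C)C=C(Br)C(C)(C)[C@]12CC[C@](C)(O)[C@@H](OC(C)=O)C2 | intermediate
17 | (2R,6S,9S,10S)-4-bromo-2-{[tert-butyl(dimethyl)silyl]oxy}-5,5,9-trimethyl-1-methylidenespiro[5.5]undec-3-ene-9,10-diol | C=C1[C@H](O[Si](C)(C)C(C)(C)C)C=C(Br)C(C)(C)[C@]12CC[C@](C)(O)[C@@H](O)C2 | intermediate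
18 | (2R,6S,9S,10S)-4-bromo-2-{[tert-butyl(dimethyl)silyl]oxy}-9-hydroxy-5,5,9-trimethyl-1-methylidenespiro[5.5]undec-3-en-10-yl methanesulfonate | C=C1[C@H](O[Si](C)(C)C(C)(C)C)C=C(Br)C(C)(C)[C@]12CC[C@](C)(O)[C@@H](OS(C)(=O)=O)C2 | intermediate
19 | tert-butyl{[(2R,6S,9S,10R)-4-bromo-9,10-epoxy-5,5,9-trimethyl-1-methylidenespiro[5.5]undec-3-en-2-yl]oxy}dimethylsilane (epoxide oxygen anti to C5) | C=C1[C@H](O[Si](C)(C)C(C)(C)C)C=C(Br)C(C)(C)[C@]12CC[C@]3(C)O[C@@H]3C2 | intermediate
20 | (2R,6S,9R,10R)-4,9-dibromo-2-{[tert-butyl(dimethyl)silyl]oxy}-5,5,9-trimethyl-1-methylidenespiro[5.5]undec-3-en-10-ol (C9 bromine cis to C5, C10 hydroxyl trans to C5) | C=C1[C@H](O[Si](C)(C)C(C)(C)C)C=C(Br)C(C)(C)[C@]12CC[C@@](C)(Br)[C@H](O)C2 | intermediate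
21 | (2R,6S,9R,10R)-4,9-dibromo-2-{[tert-butyl(dimethyl)silyl]oxy}-5,5,9-trimethyl-1-methylidenespiro[5.5]undec-3-en-10-yl trifluoromethanesulfonate | C=C1[C@H](O[Si](C)(C)C(C)(C)C)C=C(Br)C(C)(C)[C@]12CC[C@@](C)(Br)[C@H](OS(=O)(=O)C(F)(F)F)C2 | intermediate
22 | bromonium ion bridging C9 and C10 on the ring A face cis to C5 (2R,6S), as its triflate | C=C1[C@H](O[Si](C)(C)C(C)(C)C)C=C(Br)C(C)(C)[C@]12CC[C@@]3(C)[Br+][C@H]3C2.[O-]S(=O)(=O)C(F)(F)F | intermediate
23 | tert-butyl{[(2R,6S,9S,10S)-4,10-dibromo-9-chloro-5,5,9-trimethyl-1-methylidenespiro[5.5]undec-3-en-2-yl]oxy}dimethylsilane | C=C1[C@H](O[Si](C)(C)C(C)(C)C)C=C(Br)C(C)(C)[C@]12CC[C@](C)(Cl)[C@@H](Br)C2 | intermediate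
24 | (2R,6S,9S,10S)-4,10-dibromo-9-chloro-5,5,9-trimethyl-1-methylidenespiro[5.5]undec-3-en-2-ol (CNP0228180.1) | C=C1[C@H](O)C=C(Br)C(C)(C)[C@]12CC[C@](C)(Cl)[C@@H](Br)C2 | target

## Step count and least certain steps

Total: 16 steps. Longest linear sequence: 16 steps (1 to 24); 4 enters at step 3, where two molecules are incorporated.

Step 10 (key step). The likely failure is slow turnover with erosion of selectivity: the productive enamine is the more substituted, minor one, and the acceptor is a ketone. The aldol may therefore become reversible and drift towards the ketol with an equatorial methyl, the 2R centre may be mismatched with the catalyst, and the sense of induction rests on analogy (the R catalyst would answer an opposite sense).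

Step 3. The second conjugate addition may stall next to the gem-dimethyl carbon, and the enolate of 3 may add to another molecule of 3 at C3. Fallback: from 3, one equivalent of 4 under the same base gives 5, which is isolated in this variant. Me3SiOTf/Et3N converts it into methyl 3-{3-methoxy-6,6-dimethyl-5-oxo-2-[(trimethylsilyl)oxy]cyclohexa-1,3-dien-1-yl}propanoate F1, and a Tf2NH-catalysed Mukaiyama–Michael addition to 4 then forms the quaternary centre under acid; the route is rejoined at 6.

Step 2. Over-oxidation or attack at the α-carbon of the electron-rich enol ether may compete with oxidation of the γ-methylene. Fallback: from 2, LiN(iPr)2/Me3SiCl removes a γ-hydrogen (the other side is blocked) to give [(3-methoxy-6,6-dimethylcyclohexa-1,3-dien-1-yl)oxy](trimethyl)silane F2. Dimethyldioxirane gives 4-hydroxy-3-methoxy-6,6-dimethylcyclohex-2-en-1-one F3 by vinylogous Rubottom oxidation, and Dess–Martin periodinane rejoins the route at 3.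

Step 13. Closure needs the C9 oxygen antiperiplanar to the equatorial mesylate, which the diequatorial system reaches only through a non-chair form; migration of the antiperiplanar C8–C9 bond (ring contraction to an acetylcyclopentane) may overtake it. Fallback: from 17, Dess–Martin oxidation gives (2R,6S,9S)-4-bromo-2-{[tert-butyl(dimethyl)silyl]oxy}-9-hydroxy-5,5,9-trimethyl-1-methylidenespiro[5.5]undec-3-en-10-one F4. LiBH(s-Bu)3 should attack equatorially, away from the axial C1, to give (2R,6S,9S,10R)-4-bromo-2-{[tert-butyl(dimethyl)silyl]oxy}-5,5,9-trimethyl-1-methylidenespiro[5.5]undec-3-ene-9,10-diol F5. Me3SiBr should then ionise the tertiary C9–O bond; the axial C10 oxygen can bridge the cation from the lower face, so bromide enters axially from the upper face, and aqueous work-up frees the C10 hydroxyl from any trimethylsilyl group. The route is rejoined at 20.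

Step 15. Chloride may return to C10 instead of C9, giving the isomer with the halogens exchanged, or the bromonium ion may lose a proton to an allylic bromide; the doubly allylic silyl ether is also exposed to a strong electrophile. Fallback: from 19, deoxygenation with WCl6/n-BuLi gives tert-butyl{[(2R,6S)-4-bromo-5,5,9-trimethyl-1-methylidenespiro[5.5]undeca-3,9-dien-2-yl]oxy}dimethylsilane F6. Bromochlorination with N-bromosuccinimide and ClTi(OiPr)3 adds bromine and chlorine anti with chlorine at C9; the facial diastereomers would be separated, and the route is rejoined at 23.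

## Further compounds

F1 | step 3 | methyl 3-{3-methoxy-6,6-dimethyl-5-oxo-2-[(trimethylsilyl)oxy]cyclohexa-1,3-dien-1-yl}propanoate | COC(=O)CCC1=C(O[Si](C)(C)C)C(OC)=CC(=O)C1(C)C
F2 | step 2 | [(3-methoxy-6,6-dimethylcyclohexa-1,3-dien-1-yl)oxy](trimethyl)silane | COC1=CCC(C)(C)C(O[Si](C)(C)C)=C1
F3 | step 2 | 4-hydroxy-3-methoxy-6,6-dimethylcyclohex-2-en-1-one (racemic) | COC1=CC(=O)C(C)(C)CC1O
F4 | step 13 | (2R,6S,9S)-4-bromo-2-{[tert-butyl(dimethyl)silyl]oxy}-9-hydroxy-5,5,9-trimethyl-1-methylidenespiro[5.5]undec-3-en-10-one | C=C1[C@H](O[Si](C)(C)C(C)(C)C)C=C(Br)C(C)(C)[C@]12CC[C@](C)(O)C(=O)C2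
F5 | step 13 | (2R,6S,9S,10R)-4-bromo-2-{[tert-butyl(dimethyl)silyl]oxy}-5,5,9-trimethyl-1-methylidenespiro[5.5]undec-3-ene-9,10-diol | C=C1[C@H](O[Si](C)(C)C(C)(C)C)C=C(Br)C(C)(C)[C@]12CC[C@](C)(O)[C@H](O)C2
F6 | step 15 | tert-butyl{[(2R,6S)-4-bromo-5,5,9-trimethyl-1-methylidenespiro[5.5]undeca-3,9-dien-2-yl]oxy}dimethylsilane | C=C1[C@H](O[Si](C)(C)C(C)(C)C)C=C(Br)C(C)(C)[C@]12CCC(C)=CC2
A1 | alternative 1 | (6S)-4-bromo-5,5,9-trimethylspiro[5.5]undeca-3,9-dien-2-one | O=C1C[C@@]2(CCC(C)=CC2)C(C)(C)C(Br)=C1
A2 | alternative 2 | (6R)-2-methoxy-5,5-dimethylspiro[5.5]undeca-2,10-diene-1,4,9-trione | COC1=CC(=O)C(C)(C)[C@]2(CCC(=O)C=C2)C1=O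
A3 | alternative 3 | 4-bromo-5,5-dimethylspiro[5.5]undec-3-ene-2,9-dione 9-ethylene ketal | CC1(C)C(Br)=CC(=O)CC12CCC3(CC2)OCCO3
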